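**Plan**

- Retrosynthesis: the (Z)-dienyl side chain is re-closed onto O7 as a 7,8-fused 2,2-dimethylchromene, and that pyran is cut at C8–C and O7–C to a 7-O-(1,1-dimethylpropargyl) ether. The chromanone is taken back to a flavone and cut at C4a–C4, C4–C3 and O1–C2. The dihydrofuran is cut at O1–C2 and C2–C3 into a quinone methide and a benzylic sulfonium ylide.
- Enabling feature: in the pyranone ring O1–C2–C3–C4–C4a–C8a the carbonyl carbon C4 sits alone between ring A (C4a, with O1 on the adjacent C8a) and the C2–C3 pair that carries the dihydrobenzofuran arene. C4 therefore maps onto CO, C2–C3 onto an aryl acetylene, and O1/C4a onto an ortho-iodophenol.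
- Forward order of rings: dihydrofuran ([4+1] annulation), then the pyranone (three-component carbonylative annulation), reduced to the chromanone, then the pyran on ring A (propargyl Claisen cascade), which is finally opened by light to the dienylphenol.
- Protecting groups: ring A carries benzyl ethers and the dihydrobenzofuran unit MOM ethers. Hydrogenolysis frees only 5-OH and 7-OH, so the propargyl ether goes on O7 without competition, and the MOM groups are removed once the chromene is in place.
- Stereochemistry: C2/C3 of the dihydrobenzofuran (2R,3R, trans) come from the chiral sulfide bound in the ylide. C2 of the flavanone (S) comes from the chiral NHC ligand in the flavone hydrogenation. The Z alkene comes from the cyclic geometry of the [1,7]-hydrogen shift.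

Key step: step 12

Assumption: alkylation of sulfide 13 is taken to occur on the exo lone pair of sulfur, and the enantiomer of 13 that delivers 17 (step 9) is fixed in a pilot run. The sense of induction of (R,R)-SINpEt (step 13) is taken as stated; if a pilot run shows the opposite sense, the mirror-image ligand is used with no other change.

Abbreviations used in names:
- MOM = methoxymethyl; Bn = benzyl; TBS = tert-butyldimethylsilyl.
- DBF(MOM) = (2R,3R)-3-[3,5-bis(methoxymethoxy)phenyl]-6-(methoxymethoxy)-2-[4-(methoxymethoxy)phenyl]-2,3-dihydro-1-benzofuran-5-yl.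
- DBF(OH) = (2R,3R)-3-(3,5-dihydroxyphenyl)-6-hydroxy-2-(4-hydroxyphenyl)-2,3-dihydro-1-benzofuran-5-yl.
- SINpEt = 1,3-bis[(1R)-1-(naphthalen-1-yl)ethyl]imidazolidin-2-ylidene.

**Route**

Step 1
Reactants: 1 3,5-bis(benzyloxy)phenol
Product: 2 3,5-bis(benzyloxy)-2-iodophenol
Conditions: BnMe3N·ICl2 (1.0 equiv), NaHCO3, CH2Cl2/MeOH, rt
Reagents that add atoms: benzyltrimethylammonium dichloroiodate, C[N+](C)(C)Cc1ccccc1.Cl[I-]Cl
Why: Buffered electrophilic aromatic iodination, as practised on 3,5-dialkoxyphenols, should place iodine ortho to the free hydroxyl without touching the benzyl ethers, and any 4-iodo isomer is removed by chromatography.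

Step 2
Reactants: 3 5-bromo-2,4-dihydroxybenzaldehyde
Product: 4 5-bromo-2-hydroxy-4-(methoxymethoxy)benzaldehyde
Conditions: MOMCl (1.05 equiv), K2CO3, acetone, 0 °C to rt
Reagents that add atoms: chloromethyl methyl ether (MOMCl), COCCl
Why: Selective Williamson O-alkylation of the 4-hydroxyl, because the 2-hydroxyl is hydrogen-bonded to the aldehyde and is the less nucleophilic site.

Step 3
Reactants: 5 5-bromoresorcinol
Product: 6 1-bromo-3,5-bis(methoxymethoxy)benzene
Conditions: MOMCl (2.4 equiv), i-Pr2NEt, CH2Cl2, 0 °C to rt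
Reagents that add atoms: chloromethyl methyl ether (MOMCl), COCCl
Why: Williamson-type MOM ether formation on both phenols of a symmetric diol.

Step 4
Reactants: 6 1-bromo-3,5-bis(methoxymethoxy)benzene; 4 5-bromo-2-hydroxy-4-(methoxymethoxy)benzaldehyde
Product: 8 4-bromo-2-{[3,5-bis(methoxymethoxy)phenyl](hydroxy)methyl}-5-(methoxymethoxy)phenol (racemic), via arylmagnesium bromide 7 (not isolated)
Conditions: Mg, LiCl, THF, 40 °C; then 4 (0.45 equiv), −20 °C to rt; aq NH4Cl
Reagents that add atoms: none
Why: Grignard formation and 1,2-addition to the aldehyde, in which the first equivalent of 7 is consumed by the phenol and the second adds to the carbonyl; the racemic carbinol centre is of no consequence because it becomes trigonal in step 9.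

Step 5
Reactants: 8 4-bromo-2-{[3,5-bis(methoxymethoxy)phenyl](hydroxy)methyl}-5-(methoxymethoxy)phenol
Product: 9 4-bromo-2-{[3,5-bis(methoxymethoxy)phenyl](4-methylbenzenesulfonyl)methyl}-5-(methoxymethoxy)phenol (racemic)
Conditions: p-TolSO2H (1.5 equiv), MgSO4, CH2Cl2, 0 °C to rt
Reagents that add atoms: 4-methylbenzenesulfinic acid, Cc1ccc(cc1)S(=O)O
Why: SN1 substitution of the doubly activated (ortho-hydroxy, para-alkoxy) benzhydrol by the sulfinate sulfur, the standard entry to 2-(sulfonylalkyl)phenols as quinone methide precursors, under acid mild enough to spare the MOM ethers.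

Step 6
Reactants: 10 4-hydroxybenzyl alcohol
Product: 11 [4-(methoxymethoxy)phenyl]methanol
Conditions: MOMCl (1.05 equiv), K2CO3, acetone, 0 °C to rt
Reagents that add atoms: chloromethyl methyl ether (MOMCl), COCCl
Why: Chemoselective Williamson alkylation, since only the phenol is ionised by K2CO3.

Step 7
Reactants: 11 [4-(methoxymethoxy)phenyl]methanol
Product: 12 1-(bromomethyl)-4-(methoxymethoxy)benzene
Conditions: CBr4, PPh3, CH2Cl2, 0 °C; used at once
Reagents that add atoms: tetrabromomethane, BrC(Br)(Br)Br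
Why: Appel bromination of the benzylic alcohol under neutral conditions that the MOM ether tolerates.

Step 8
Reactants: 12 1-(bromomethyl)-4-(methoxymethoxy)benzene; 13 isothiocineole, whichever enantiomer leads to (2R,3R)-17
Product: 14 6-[4-(methoxymethoxy)benzyl]-4,7,7-trimethyl-6-thiabicyclo[3.2.1]octan-6-ium tetrafluoroborate (benzyl on the exo face of sulfur)
Conditions: NaBF4, CH2Cl2/H2O, rt
Reagents that add atoms: sodium tetrafluoroborate, [Na+].F[B-](F)(F)F
Why: SN2 S-alkylation of the sulfide with the benzylic bromide and anion exchange to the non-nucleophilic tetrafluoroborate, which prevents dealkylation by bromide.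

Step 9
Reactants: 9 4-bromo-2-{[3,5-bis(methoxymethoxy)phenyl](4-methylbenzenesulfonyl)methyl}-5-(methoxymethoxy)phenol; 14 sulfonium tetrafluoroborate
Product: 17 (2R,3R)-5-bromo-3-[3,5-bis(methoxymethoxy)phenyl]-6-(methoxymethoxy)-2-[4-(methoxymethoxy)phenyl]-2,3-dihydro-1-benzofuran, via quinone methide 15 (not isolated), via sulfonium ylide 16 (not isolated)
Conditions: Cs2CO3 (2.5 equiv), MeCN/CH2Cl2, −20 °C to rt
Reagents that add atoms: none
Why: Proposed new method: Cs2CO3 eliminates sulfinate from 9 to give quinone methide 15 and deprotonates 14 to the benzylic ylide 16; conjugate addition of 16 to the methide carbon followed by SN2 displacement of the sulfide by the phenoxide (5-exo-tet, inversion at the ylide carbon) closes the dihydrofuran, the anti betaine leading to the trans ring; the rigid bicyclic sulfide fixes the ylide conformation and shields one face, which with the appropriate enantiomer should set C2 and, through the anti addition, C3 as (2R,3R); the closest known reactions are the racemic [4+1] annulation of sulfur ylides with quinone methides released from 2-(sulfonylalkyl)phenols and the isothiocineole-mediated asymmetric epoxidation of aldehydes with benzylic sulfonium salts.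

Step 10
Reactants: 17 (2R,3R)-5-bromo-3-[3,5-bis(methoxymethoxy)phenyl]-6-(methoxymethoxy)-2-[4-(methoxymethoxy)phenyl]-2,3-dihydro-1-benzofuran
Product: 18 [(DBF(MOM))ethynyl]trimethylsilane
Conditions: Me3SiC≡CH, PdCl2(PhCN)2 (3 mol%), P(t-Bu)3 (6 mol%), CuI (2 mol%), i-Pr2NH, 1,4-dioxane, 50 °C
Reagents that add atoms: ethynyltrimethylsilane, C#C[Si](C)(C)C
Why: Sonogashira coupling in which the bulky electron-rich phosphine allows oxidative addition into the electron-rich, ortho-alkoxylated aryl bromide at moderate temperature.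

Step 11
Reactants: 18 [(DBF(MOM))ethynyl]trimethylsilane
Product: 19 (2R,3R)-5-ethynyl-3-[3,5-bis(methoxymethoxy)phenyl]-6-(methoxymethoxy)-2-[4-(methoxymethoxy)phenyl]-2,3-dihydro-1-benzofuran
Conditions: K2CO3 (cat.), MeOH/THF, rt
Reagents that add atoms: none
Why: Base-catalysed protodesilylation (methanolysis) of the alkynylsilane, which leaves the MOM ethers and both benzylic stereocentres untouched.

Step 12
Reactants: 2 3,5-bis(benzyloxy)-2-iodophenol; 19 (2R,3R)-5-ethynyl-3-[3,5-bis(methoxymethoxy)phenyl]-6-(methoxymethoxy)-2-[4-(methoxymethoxy)phenyl]-2,3-dihydro-1-benzofuran; 20 carbon monoxide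
Product: 22 5,7-bis(benzyloxy)-2-(DBF(MOM))-4H-chromen-4-one, via ynone 21 (not isolated)
Conditions: PdCl2(dppf) (5 mol%), CO (10 bar), Et2NH, 80 °C
Reagents that add atoms: none
Why: Zerovalent palladium inserts into the C–I bond of 2, CO inserts to give the aroyl–palladium species, and coupling with the amine-activated terminal alkyne 19 forms the C4a–C4 and C4–C3 bonds of ynone 21. The closest known reaction is the palladium-catalysed carbonylative Sonogashira annulation of ortho-iodophenols with aryl acetylenes to flavones in a secondary amine. The pyranone ring then closes by 6-endo-dig oxa-Michael addition of the phenoxide oxygen to the ynone β-carbon, which makes the O1–C2 bond. No stereocentre is created, and the two benzylic centres of the dihydrobenzofuran are remote from every reacting atom and are not epimerised by the amine. The step needs 6-endo closure to the flavone over 5-exo closure to the aurone and carbonylation over direct Sonogashira coupling; the Et2NH medium and the polarisation of the ynone by its electron-rich aryl group secure the first, the CO pressure the second.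

Step 13
Reactants: 22 5,7-bis(benzyloxy)-2-(DBF(MOM))-4H-chromen-4-one
Product: 24 (2S)-5,7-bis(benzyloxy)-2-(DBF(MOM))-2,3-dihydro-4H-chromen-4-one, via flavan-4-ol 23 (not isolated)
Conditions: [Ru(cod)(2-methylallyl)2] (5 mol%), (R,R)-SINpEt·HBF4 (10 mol%), KOt-Bu (15 mol%), H2 (100 bar), toluene, 40 °C; then silica filtration, Dess–Martin periodinane, pyridine, CH2Cl2, 0 °C to rt
Reagents that add atoms: none
Why: Ruthenium–NHC-catalysed asymmetric hydrogenation of flavones, in which the chiral carbene ligand selects the face of C2=C3 and sets C2 as S under catalyst control (the benzofuran stereocentres are too remote to interfere); the C4 ketone is hydrogenated as well, to the 2,4-cis alcohol 23, and Dess–Martin oxidation of the crude alcohol restores the ketone under near-neutral conditions that do not open the flavanone ring, so C2 is retained.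

Step 14
Reactants: 24 (2S)-5,7-bis(benzyloxy)-2-(DBF(MOM))-2,3-dihydro-4H-chromen-4-one
Product: 25 (2S)-2-(DBF(MOM))-5,7-dihydroxy-2,3-dihydro-4H-chromen-4-one
Conditions: H2 (1 atm), Pd/C (10 wt% palladium on carbon), EtOAc/MeOH, rt
Reagents that add atoms: none
Why: Palladium-catalysed hydrogenolysis of the two aryl benzyl ethers, which at atmospheric pressure should be much faster than cleavage of the cyclic benzylic C–O bonds of the flavanone and the dihydrobenzofuran and leaves the MOM acetals and the chelated ketone intact.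

Step 15
Reactants: 25 (2S)-2-(DBF(MOM))-5,7-dihydroxy-2,3-dihydro-4H-chromen-4-one
Product: 26 (2S)-2-(DBF(MOM))-5-hydroxy-7-[(2-methylbut-3-yn-2-yl)oxy]-2,3-dihydro-4H-chromen-4-one
Conditions: 3-chloro-3-methylbut-1-yne (1.2 equiv), DBU (1.1 equiv), CuCl2 (1 mol%), MeCN, −5 °C
Reagents that add atoms: 3-chloro-3-methylbut-1-yne, C#CC(C)(C)Cl
Why: Copper-catalysed propargylic O-alkylation of the only readily ionised phenol, since the 7-OH (para to the C4 carbonyl) is deprotonated by DBU while the 5-OH stays locked in its hydrogen bond to C4=O, every other phenol is a MOM ether, and the low temperature protects C2.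

Step 16
Reactants: 26 (2S)-2-(DBF(MOM))-5-hydroxy-7-[(2-methylbut-3-yn-2-yl)oxy]-2,3-dihydro-4H-chromen-4-one
Product: 29 (2S)-2-(DBF(MOM))-5-hydroxy-8,8-dimethyl-2,3-dihydro-4H,8H-pyrano[2,3-f]chromen-4-one, via allenylphenol 27 (not isolated), via quinone methide 28 (not isolated)
Conditions: DMF (amine-free, degassed), 130 °C, dark
Reagents that add atoms: none
Why: Aromatic propargyl Claisen rearrangement to C8, tautomerisation to 27, [1,5]-hydrogen shift to 28 and 6π oxa-electrocyclisation give the 2,2-dimethylchromene; the hydrogen bond between 5-OH and C4=O should direct the migration to C8 and not C6, as in the cyclisation of 5-hydroxy-7-(1,1-dimethylpropargyloxy) chromones and isoflavones to angular pyrano compounds, and any linear isomer is removed by chromatography.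

Step 17
Reactants: 29 (2S)-2-(DBF(MOM))-5-hydroxy-8,8-dimethyl-2,3-dihydro-4H,8H-pyrano[2,3-f]chromen-4-one
Product: 30 (2S)-2-(DBF(OH))-5-hydroxy-8,8-dimethyl-2,3-dihydro-4H,8H-pyrano[2,3-f]chromen-4-one
Conditions: HCl (2 M aq), MeOH/THF, 40 °C
Reagents that add atoms: none
Why: Acid-catalysed acetal exchange (methanolysis) removes the four aryl MOM ethers, and the chromene on the carbonyl-deactivated ring A, the flavanone C2 and the thermodynamically preferred trans-dihydrobenzofuran should all tolerate dilute acid at this temperature.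

Step 18
Reactants: 30 (2S)-2-(DBF(OH))-5-hydroxy-8,8-dimethyl-2,3-dihydro-4H,8H-pyrano[2,3-f]chromen-4-one
Product: 32 (2S)-2-(DBF(OH))-5,7-dihydroxy-8-[(1Z)-3-methylbuta-1,3-dien-1-yl]-2,3-dihydro-4H-chromen-4-one (CNP0284772.1), via quinone methide 31 (not isolated)
Conditions: hν (365 nm LED), degassed MeCN, 0 °C, stopped at partial conversion, 30 recycled
Reagents that add atoms: none
Why: Photochemical 6π electrocyclic ring opening of the 2,2-dimethyl-2H-chromene to 31 followed by a thermal [1,7]-hydrogen shift from a methyl group to the carbonyl oxygen is the known route from 2,2-dimethylchromenes to ortho-(3-methylbuta-1,3-dienyl)phenols, and its eight-membered cyclic transition state (s-cis about the former pyran C3–C4 bond) delivers the Z alkene.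

**Compound list**

1 | 3,5-bis(benzyloxy)phenol | Oc1cc(OCc2ccccc2)cc(OCc2ccccc2)c1 | starting material
2 | 3,5-bis(benzyloxy)-2-iodophenol | Oc1cc(OCc2ccccc2)cc(OCc2ccccc2)c1I | intermediate
3 | 5-bromo-2,4-dihydroxybenzaldehyde | O=Cc1cc(Br)c(O)cc1O | starting material
4 | 5-bromo-2-hydroxy-4-(methoxymethoxy)benzaldehyde | O=Cc1cc(Br)c(OCOC)cc1O | intermediate
5 | 5-bromoresorcinol (5-bromobenzene-1,3-diol) | Oc1cc(O)cc(Br)c1 | starting material
6 | 1-bromo-3,5-bis(methoxymethoxy)benzene | COCOc1cc(Br)cc(OCOC)c1 | intermediate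
7 | [3,5-bis(methoxymethoxy)phenyl]magnesium bromide (formed in the flask) | COCOc1cc([Mg]Br)cc(OCOC)c1 | intermediate
8 | 4-bromo-2-{[3,5-bis(methoxymethoxy)phenyl](hydroxy)methyl}-5-(methoxymethoxy)phenol, racemic | OC(c1cc(OCOC)cc(OCOC)c1)c1cc(Br)c(OCOC)cc1O | intermediate
9 | 4-bromo-2-{[3,5-bis(methoxymethoxy)phenyl](4-methylbenzenesulfonyl)methyl}-5-(methoxymethoxy)phenol, racemic | Cc1ccc(cc1)S(=O)(=O)C(c1cc(OCOC)cc(OCOC)c1)c1cc(Br)c(OCOC)cc1O | intermediate
10 | 4-hydroxybenzyl alcohol | OCc1ccc(O)cc1 | starting material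
11 | [4-(methoxymethoxy)phenyl]methanol | COCOc1ccc(CO)cc1 | intermediate
12 | 1-(bromomethyl)-4-(methoxymethoxy)benzene | COCOc1ccc(CBr)cc1 | intermediate
13 | 4,7,7-trimethyl-6-thiabicyclo[3.2.1]octane (isothiocineole, one enantiomer; its stereochemistry is not shown here or in 14 and 16) | CC1CCC2CC1SC2(C)C | starting material
14 | 6-[4-(methoxymethoxy)benzyl]-4,7,7-trimethyl-6-thiabicyclo[3.2.1]octan-6-ium tetrafluoroborate, benzyl exo on sulfur | CC1CCC2CC1[S+](Cc1ccc(OCOC)cc1)C2(C)C.F[B-](F)(F)F | intermediate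
15 | 4-bromo-6-[3,5-bis(methoxymethoxy)benzylidene]-3-(methoxymethoxy)cyclohexa-2,4-dien-1-one (ortho-quinone methide, alkene geometry not defined, formed in the flask) | O=C1C=C(OCOC)C(Br)=CC1=Cc1cc(OCOC)cc(OCOC)c1 | intermediate
16 | [4-(methoxymethoxy)phenyl]methylide of the sulfonium ion of 14 (formed in the flask) | CC1CCC2CC1[S+]([CH-]c1ccc(OCOC)cc1)C2(C)C | intermediate
17 | (2R,3R)-5-bromo-3-[3,5-bis(methoxymethoxy)phenyl]-6-(methoxymethoxy)-2-[4-(methoxymethoxy)phenyl]-2,3-dihydro-1-benzofuran (trans) | Brc1cc2c(cc1OCOC)O[C@@H](c1ccc(OCOC)cc1)[C@@H]2c1cc(OCOC)cc(OCOC)c1 | intermediate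
18 | [(DBF(MOM))ethynyl]trimethylsilane | C[Si](C)(C)C#Cc1cc2c(cc1OCOC)O[C@@H](c1ccc(OCOC)cc1)[C@@H]2c1cc(OCOC)cc(OCOC)c1 | intermediate
19 | (2R,3R)-5-ethynyl-3-[3,5-bis(methoxymethoxy)phenyl]-6-(methoxymethoxy)-2-[4-(methoxymethoxy)phenyl]-2,3-dihydro-1-benzofuran | C#Cc1cc2c(cc1OCOC)O[C@@H](c1ccc(OCOC)cc1)[C@@H]2c1cc(OCOC)cc(OCOC)c1 | intermediate
20 | carbon monoxide | [C-]#[O+] | starting material
21 | 1-[2,4-bis(benzyloxy)-6-hydroxyphenyl]-3-(DBF(MOM))prop-2-yn-1-one (formed in the flask) | Oc1cc(OCc2ccccc2)cc(OCc2ccccc2)c1C(=O)C#Cc1cc2c(cc1OCOC)O[C@@H](c1ccc(OCOC)cc1)[C@@H]2c1cc(OCOC)cc(OCOC)c1 | intermediate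
22 | 5,7-bis(benzyloxy)-2-(DBF(MOM))-4H-chromen-4-one (flavone) | O=c1cc(-c2cc3c(cc2OCOC)O[C@@H](c2ccc(OCOC)cc2)[C@@H]3c2cc(OCOC)cc(OCOC)c2)oc2cc(OCc3ccccc3)cc(OCc3ccccc3)c12 | intermediate
23 | (2S,4S)-5,7-bis(benzyloxy)-2-(DBF(MOM))-3,4-dihydro-2H-chromen-4-ol (2,4-cis flavan-4-ol, formed in the flask) | c1ccc(cc1)COc1cc(OCc3ccccc3)c2c(c1)O[C@H](c1cc3c(cc1OCOC)O[C@@H](c1ccc(OCOC)cc1)[C@@H]3c1cc(OCOC)cc(OCOC)c1)C[C@@H]2O | intermediate
24 | (2S)-5,7-bis(benzyloxy)-2-(DBF(MOM))-2,3-dihydro-4H-chromen-4-one (flavanone) | c1ccc(cc1)COc1cc(OCc3ccccc3)c2c(c1)O[C@H](c1cc3c(cc1OCOC)O[C@@H](c1ccc(OCOC)cc1)[C@@H]3c1cc(OCOC)cc(OCOC)c1)CC2=O | intermediate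
25 | (2S)-2-(DBF(MOM))-5,7-dihydroxy-2,3-dihydro-4H-chromen-4-one | Oc1cc(O)c2c(c1)O[C@H](c1cc3c(cc1OCOC)O[C@@H](c1ccc(OCOC)cc1)[C@@H]3c1cc(OCOC)cc(OCOC)c1)CC2=O | intermediate
26 | (2S)-2-(DBF(MOM))-5-hydroxy-7-[(2-methylbut-3-yn-2-yl)oxy]-2,3-dihydro-4H-chromen-4-one | C#CC(C)(C)Oc1cc(O)c2c(c1)O[C@H](c1cc3c(cc1OCOC)O[C@@H](c1ccc(OCOC)cc1)[C@@H]3c1cc(OCOC)cc(OCOC)c1)CC2=O | intermediate
27 | (2S)-2-(DBF(MOM))-5,7-dihydroxy-8-(3-methylbuta-1,2-dien-1-yl)-2,3-dihydro-4H-chromen-4-one (formed in the flask) | CC(C)=C=Cc1c(O)cc(O)c2c1O[C@H](c1cc3c(cc1OCOC)O[C@@H](c1ccc(OCOC)cc1)[C@@H]3c1cc(OCOC)cc(OCOC)c1)CC2=O | intermediate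
28 | (2S,8Z)-2-(DBF(MOM))-5-hydroxy-8-(3-methylbut-2-en-1-ylidene)-2,3-dihydro-4H-chromene-4,7(8H)-dione (ortho-quinone methide, side chain syn to the C7 carbonyl, formed in the flask) | CC(C)=C/C=C1\C(=O)C=C(O)C2=C1O[C@H](c1cc3c(cc1OCOC)O[C@@H](c1ccc(OCOC)cc1)[C@@H]3c1cc(OCOC)cc(OCOC)c1)CC2=O | intermediate
29 | (2S)-2-(DBF(MOM))-5-hydroxy-8,8-dimethyl-2,3-dihydro-4H,8H-pyrano[2,3-f]chromen-4-one (2,2-dimethylpyran fused at O7–C8 of the flavanone) | CC1(C)C=Cc2c(O1)cc(O)c1c2O[C@H](c2cc3c(cc2OCOC)O[C@@H](c2ccc(OCOC)cc2)[C@@H]3c2cc(OCOC)cc(OCOC)c2)CC1=O | intermediate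
30 | (2S)-2-(DBF(OH))-5-hydroxy-8,8-dimethyl-2,3-dihydro-4H,8H-pyrano[2,3-f]chromen-4-one | CC1(C)C=Cc2c(O1)cc(O)c1c2O[C@H](c2cc3c(cc2O)O[C@@H](c2ccc(O)cc2)[C@@H]3c2cc(O)cc(O)c2)CC1=O | intermediate
31 | (2S,8Z)-2-(DBF(OH))-5-hydroxy-8-(3-methylbut-2-en-1-ylidene)-2,3-dihydro-4H-chromene-4,7(8H)-dione (ortho-quinone methide, side chain syn to the C7 carbonyl, formed in the flask) | CC(C)=C/C=C1\C(=O)C=C(O)C2=C1O[C@H](c1cc3c(cc1O)O[C@@H](c1ccc(O)cc1)[C@@H]3c1cc(O)cc(O)c1)CC2=O | intermediate
32 | (2S)-2-[(2R,3R)-3-(3,5-dihydroxyphenyl)-6-hydroxy-2-(4-hydroxyphenyl)-2,3-dihydro-1-benzofuran-5-yl]-5,7-dihydroxy-8-[(1Z)-3-methylbuta-1,3-dien-1-yl]-2,3-dihydro-4H-chromen-4-one (CNP0284772.1) | C=C(C)/C=C\c1c(O)cc(O)c2c1O[C@H](c1cc3c(cc1O)O[C@@H](c1ccc(O)cc1)[C@@H]3c1cc(O)cc(O)c1)CC2=O | target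

**Step count and risks**

Total step count: 18.
Longest linear sequence: 13 steps (steps 3, 4, 5 and 9 to 18 from 5-bromoresorcinol 5; equally steps 6 to 18 from 4-hydroxybenzyl alcohol 10).

Steps most likely to fail:

1. Step 9. The process at risk is the transfer of chirality from the sulfide: weak facial discrimination of the ylide in the conjugate addition, or reversible betaine formation that erodes the trans preference, would give material of low enantiomeric or diastereomeric purity. The fallback sets out from bromide 12 (with sulfone 9 as partner) and returns at 17. Bromide 12 is treated with tetrahydrothiophene and NaBF4 to give the achiral salt 1-[4-(methoxymethoxy)benzyl]thiolan-1-ium tetrafluoroborate F1. Its Cs2CO3-mediated annulation with 9 is the established racemic [4+1] reaction of sulfur ylides with quinone methides and should give 17 together with its mirror image, (2S,3S)-5-bromo-3-[3,5-bis(methoxymethoxy)phenyl]-6-(methoxymethoxy)-2-[4-(methoxymethoxy)phenyl]-2,3-dihydro-1-benzofuran F2, as the racemic trans compound. Preparative SFC on an amylose tris(3,5-dimethylphenylcarbamate) phase removes F2 and leaves 17 for step 10.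

2. Step 18. The processes at risk are electron or hydrogen transfer from the free phenol rings to the excited chelated ketone, addition of phenolic OH to the photogenerated quinone methide, and over-irradiation of the product to the E isomer. The fallback sets out from 30 and returns at 32; it moves the ring opening onto a masked substrate and ends with a fluoride unmasking instead of a protecting-group-free photoreaction. TBSCl and imidazole (DMF, 0 °C) silylate the four non-chelated phenols of 30 to give the tetrakis(tert-butyldimethylsilyl) ether of 30 at the benzofuran 6-OH, the 4-hydroxyphenyl OH and both resorcinol OH groups F3. Irradiation of F3 under the conditions of step 18 passes through the tetra-O-silylated quinone methide F4 and should give the tetra-O-silylated (Z)-dienylphenol with free 5-OH and 7-OH F5. Et3N·3HF (THF, 0 °C) then removes the silyl groups without acid strong enough to re-close the chromene and gives 32.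

3. Step 13. The process at risk is poor facial selectivity or stalled turnover of the chiral ruthenium catalyst on the hindered, ortho-substituted, polyoxygenated flavone. The fallback sets out from 22 and returns at 24, with no oxidation needed. Conjugate reduction of 22 with LiBH(s-Bu)3 (THF, −78 °C) gives flavanone 24 together with its C2 epimer, (2R)-5,7-bis(benzyloxy)-2-(DBF(MOM))-2,3-dihydro-4H-chromen-4-one F6. The two are diastereomers, because the benzofuran centres are fixed, and are separated by chromatography. F6 is recycled by NaOAc-mediated equilibration (EtOH, reflux) through the ring-opened chalcone and separated again.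

Further compounds
F1 | step 9 | 1-[4-(methoxymethoxy)benzyl]thiolan-1-ium tetrafluoroborate | COCOc1ccc(C[S+]2CCCC2)cc1.F[B-](F)(F)F
F2 | step 9 | (2S,3S)-5-bromo-3-[3,5-bis(methoxymethoxy)phenyl]-6-(methoxymethoxy)-2-[4-(methoxymethoxy)phenyl]-2,3-dihydro-1-benzofuran (enantiomer of 17) | Brc1cc2c(cc1OCOC)O[C@H](c1ccc(OCOC)cc1)[C@H]2c1cc(OCOC)cc(OCOC)c1
F3 | step 18 | tetrakis(tert-butyldimethylsilyl) ether of 30 (benzofuran 6-O, 4-hydroxyphenyl O and both resorcinol O silylated, 5-OH free) | CC1(C)C=Cc2c(O1)cc(O)c1c2O[C@H](c2cc3c(cc2O[Si](C)(C)C(C)(C)C)O[C@@H](c2ccc(O[Si](C)(C)C(C)(C)C)cc2)[C@@H]3c2cc(O[Si](C)(C)C(C)(C)C)cc(O[Si](C)(C)C(C)(C)C)c2)CC1=O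
F4 | step 18 | tetrakis(tert-butyldimethylsilyl) ether of quinone methide 31 at the same four oxygens (formed in the flask) | CC(C)=C/C=C1\C(=O)C=C(O)C2=C1O[C@H](c1cc3c(cc1O[Si](C)(C)C(C)(C)C)O[C@@H](c1ccc(O[Si](C)(C)C(C)(C)C)cc1)[C@@H]3c1cc(O[Si](C)(C)C(C)(C)C)cc(O[Si](C)(C)C(C)(C)C)c1)CC2=O
F5 | step 18 | tetrakis(tert-butyldimethylsilyl) ether of 32 at the same four oxygens (5-OH and 7-OH free, Z diene) | C=C(C)/C=C\c1c(O)cc(O)c2c1O[C@H](c1cc3c(cc1O[Si](C)(C)C(C)(C)C)O[C@@H](c1ccc(O[Si](C)(C)C(C)(C)C)cc1)[C@@H]3c1cc(O[Si](C)(C)C(C)(C)C)cc(O[Si](C)(C)C(C)(C)C)c1)CC2=O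
F6 | step 13 | (2R)-5,7-bis(benzyloxy)-2-(DBF(MOM))-2,3-dihydro-4H-chromen-4-one (C2 epimer of 24) | c1ccc(cc1)COc1cc(OCc3ccccc3)c2c(c1)O[C@@H](c1cc3c(cc1OCOC)O[C@@H](c1ccc(OCOC)cc1)[C@@H]3c1cc(OCOC)cc(OCOC)c1)CC2=O
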